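The dihydropyran (O1, C2 methyl, C3 hydroxymethyl, C4 acetate arm, C5 ester, C6 enol ether CH) is opened across its enol ether bond O1–C6 and its ring bond C5–C4, which releases C6, C5 and the methyl ester as methyl propiolate. The key step exploits the vinylogous carbonate O1–C6=C5–CO2Me of this ring and the 1,5-diester relation between the C5 ester and the C4 acetate arm: a phosphine-triggered oxa-Michael/Michael cascade joins the C2 alkoxide to C6 and C5 to C4 in one operation and sets C4 from C2 and C3. Its precursor is an acyclic (E)-δ-hydroxy enoate that already carries the benzyl-protected hydroxytyrosol ester; C2 and C3 come from methyl (R)-3-hydroxybutanoate by Fráter–Seebach alkylation.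

Key step: step 6

Remark on the chemistry: the catechol and the primary alcohol are carried as benzyl ethers so that a single hydrogenolysis ends the route; 2-[3,4-bis(benzyloxy)phenyl]ethanol is made from hydroxytyrosol and is not assumed to be purchasable.

Step 1
Reactants: 1 hydroxytyrosol [2-(3,4-dihydroxyphenyl)ethanol]
Product: 2 2-[3,4-bis(benzyloxy)phenyl]ethanol
Conditions: BnBr (2.2 equiv), K2CO3 (2.5 equiv), acetone, reflux, N2
Reagents that add atoms: benzyl bromide BrCc1ccccc1
Why: Williamson ether synthesis in which K2CO3 deprotonates only the two phenols, so the aliphatic alcohol should stay free.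

Step 2
Reactants: 2 2-[3,4-bis(benzyloxy)phenyl]ethanol; 3 (triphenylphosphoranylidene)ketene (Bestmann ylide)
Product: 4 2-[3,4-bis(benzyloxy)phenyl]ethyl (triphenylphosphoranylidene)acetate
Conditions: toluene, 90 °C
Reagents that add atoms: none
Why: Addition of the alcohol O–H across the cumulated C=C of the Bestmann ylide should give the stabilized ester ylide directly, with no by-product.

Step 3
Reactants: 5 methyl (R)-3-hydroxybutanoate
Product: 7 methyl (2R,3R)-2-[(benzyloxy)methyl]-3-hydroxybutanoate, via dilithium alkoxide enolate 6 (not isolated)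
Conditions: LiN(iPr)2 (2.2 equiv), THF, −78 to −20 °C; then BnOCH2Cl (1.1 equiv), DMPU, −78 to −10 °C; aqueous work-up
Reagents that add atoms: benzyl chloromethyl ether ClCOCc1ccccc1
Why: Fráter–Seebach alkylation, in which the lithium-chelated alkoxide enolate is alkylated on the face away from the C3 methyl group, so the anti (2R,3R) ester should form with the new centre set by the chiral-pool carbinol.

Step 4
Reactants: 7 methyl (2R,3R)-2-[(benzyloxy)methyl]-3-hydroxybutanoate
Product: 8 (2R,3R)-2-[(benzyloxy)methyl]butane-1,3-diol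
Conditions: LiAlH4, THF, 0 °C to rt; Fieser work-up
Reagents that add atoms: none
Why: Hydride reduction of the ester to the primary alcohol, which should leave the benzyl ether and both stereocentres untouched.

Step 5
Reactants: 8 (2R,3R)-2-[(benzyloxy)methyl]butane-1,3-diol; 4 2-[3,4-bis(benzyloxy)phenyl]ethyl (triphenylphosphoranylidene)acetate
Product: 10 2-[3,4-bis(benzyloxy)phenyl]ethyl (2E,4R,5R)-4-[(benzyloxy)methyl]-5-hydroxyhex-2-enoate, via β-hydroxy aldehyde 9 (not isolated)
Conditions: TEMPO (0.2 equiv), PhI(OAc)2 (1.1 equiv), CH2Cl2, rt; then 4 (1.5 equiv), rt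
Reagents that add atoms: none
Why: The oxoammonium (TEMPO/PhI(OAc)2) oxidation is selective for the primary carbinol, and the Wittig reaction of the stabilized ylide in the same flask should give the E-enoate under near-neutral conditions before the α-centre of the aldehyde can epimerize.

Step 6
Reactants: 10 2-[3,4-bis(benzyloxy)phenyl]ethyl (2E,4R,5R)-4-[(benzyloxy)methyl]-5-hydroxyhex-2-enoate; 11 methyl propiolate
Product: 12 methyl (2R,3R,4S)-4-{2-[2-(3,4-bis(benzyloxy)phenyl)ethoxy]-2-oxoethyl}-3-[(benzyloxy)methyl]-2-methyl-3,4-dihydro-2H-pyran-5-carboxylate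
Conditions: PMe3 (0.2 equiv), 11 (1.3 equiv, syringe pump), toluene (0.01 M), 0 °C to rt
Reagents that add atoms: none
Why: Proposed new method: PMe3 adds to methyl propiolate and the zwitterion deprotonates the C2 hydroxyl of 10; the alkoxide then adds to the β-carbon of the propiolate (bond O1–C6) to give an allenolate whose α-carbon (C5) attacks the enoate β-carbon C4 before it is protonated, and the resulting ester enolate takes its proton from the next molecule of 10, which carries the chain. The closest known reaction type is the Lewis-base- or carbonate-mediated oxa-Michael/Michael annulation of 2-hydroxyaryl enones, enoates and nitroalkenes with alkynoates to 4H-chromenes, extended here to an aliphatic δ-hydroxy enoate; the phosphine-catalysed addition of alcohols to propiolates is itself standard. The dihydropyran ring closes by a 6-(enolexo)-exo-trig Michael addition. The new C4 stereocentre is controlled by the existing C2 and C3 centres through a chair-like transition state in which the C2 methyl, the C3 benzyloxymethyl and the enoate arm are all equatorial, so that C5 should attack anti to the benzyloxymethyl group and the 3,4-trans (4S) isomer should result. The step needs ring closure to outrun protonation of the allenolate, which would stop at the open-chain β-alkoxyacrylate; high dilution and slow addition of the propiolate keep proton donors scarce without slowing the intramolecular step, and the E geometry of the enoate, together with the impossibility of a four-membered oxa-Michael closure, leaves C4 as the only electrophilic carbon within reach.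

Step 7
Reactants: 12 methyl (2R,3R,4S)-4-{2-[2-(3,4-bis(benzyloxy)phenyl)ethoxy]-2-oxoethyl}-3-[(benzyloxy)methyl]-2-methyl-3,4-dihydro-2H-pyran-5-carboxylate
Product: 13 methyl (2R,3R,4S)-4-{2-[2-(3,4-dihydroxyphenyl)ethoxy]-2-oxoethyl}-3-(hydroxymethyl)-2-methyl-3,4-dihydro-2H-pyran-5-carboxylate (CNP0204147.1)
Conditions: H2 (1 atm), Pd(OH)2 on carbon, EtOAc, rt
Reagents that add atoms: none
Why: Catalytic hydrogenolysis should cleave the two aryl benzyl ethers and the primary alkyl benzyl ether, while the push-pull C5=C6 double bond of the vinylogous carbonate is resistant to hydrogenation at 1 atm and the neutral medium should not induce lactonization of the freed alcohol.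

Compound list
1 | hydroxytyrosol, 2-(3,4-dihydroxyphenyl)ethanol | OCCc1ccc(O)c(O)c1 | starting material
2 | 2-[3,4-bis(benzyloxy)phenyl]ethanol | OCCc1ccc(OCc2ccccc2)c(OCc2ccccc2)c1 | intermediate
3 | (triphenylphosphoranylidene)ketene | O=C=C=P(c1ccccc1)(c1ccccc1)c1ccccc1 | starting material
4 | 2-[3,4-bis(benzyloxy)phenyl]ethyl (triphenylphosphoranylidene)acetate | O=C(C=P(c1ccccc1)(c1ccccc1)c1ccccc1)OCCc1ccc(OCc2ccccc2)c(OCc2ccccc2)c1 | intermediate
5 | methyl (R)-3-hydroxybutanoate | C[C@@H](O)CC(=O)OC | starting material
6 | dilithium alkoxide enolate of methyl (R)-3-hydroxybutanoate | [Li+].[Li+].[O-][C@H](C)C=C([O-])OC | intermediate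
7 | methyl (2R,3R)-2-[(benzyloxy)methyl]-3-hydroxybutanoate | O[C@H](C)[C@@H](COCc1ccccc1)C(=O)OC | intermediate
8 | (2R,3R)-2-[(benzyloxy)methyl]butane-1,3-diol | O[C@H](C)[C@@H](COCc1ccccc1)CO | intermediate
9 | (2R,3R)-2-[(benzyloxy)methyl]-3-hydroxybutanal | O[C@H](C)[C@@H](COCc1ccccc1)C=O | intermediate
10 | 2-[3,4-bis(benzyloxy)phenyl]ethyl (2E,4R,5R)-4-[(benzyloxy)methyl]-5-hydroxyhex-2-enoate | O[C@H](C)[C@@H](COCc1ccccc1)/C=C/C(=O)OCCc1ccc(OCc2ccccc2)c(OCc2ccccc2)c1 | intermediate
11 | methyl propiolate | C#CC(=O)OC | starting material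
12 | methyl (2R,3R,4S)-4-{2-[2-(3,4-bis(benzyloxy)phenyl)ethoxy]-2-oxoethyl}-3-[(benzyloxy)methyl]-2-methyl-3,4-dihydro-2H-pyran-5-carboxylate | COC(=O)C1=CO[C@H](C)[C@@H](COCc2ccccc2)[C@@H]1CC(=O)OCCc1ccc(OCc2ccccc2)c(OCc2ccccc2)c1 | intermediate
13 | methyl (2R,3R,4S)-4-{2-[2-(3,4-dihydroxyphenyl)ethoxy]-2-oxoethyl}-3-(hydroxymethyl)-2-methyl-3,4-dihydro-2H-pyran-5-carboxylate | COC(=O)C1=CO[C@H](C)[C@@H](CO)[C@@H]1CC(=O)OCCc1ccc(O)c(O)c1 | target

Total step count: 7. Longest linear sequence: 5 steps (steps 3, 4, 5, 6, 7 from methyl (R)-3-hydroxybutanoate; the hydroxytyrosol branch, steps 1, 2, 5, 6, 7, is equally long).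

Steps most likely to fail

Step 6 (proposed new method). The allenolate may be protonated before it closes the ring, so that the reaction stops after the oxa-Michael addition, or the attack on C4 may show poor facial selectivity. The fallback uses known chemistry only, sets out from 10 and comes back to the route at 12. The N-methylmorpholine-catalysed oxa-Michael addition of 10 to methyl propiolate 11 (CH2Cl2, rt) should give the open-chain adduct 2-[3,4-bis(benzyloxy)phenyl]ethyl (2E,4R,5R)-4-[(benzyloxy)methyl]-5-{[(1E)-3-methoxy-3-oxoprop-1-en-1-yl]oxy}hex-2-enoate F1. Iodination and elimination at the α-carbon of the β-alkoxyacrylate (N-iodosuccinimide, AcOH, CH2Cl2; then Et3N) should give the vinyl iodide 2-[3,4-bis(benzyloxy)phenyl]ethyl (2E,4R,5R)-4-[(benzyloxy)methyl]-5-{[(1Z)-2-iodo-3-methoxy-3-oxoprop-1-en-1-yl]oxy}hex-2-enoate F2. A 6-exo-trig vinyl radical cyclization onto the enoate (Bu3SnH, AIBN, benzene, 80 °C, slow addition) should then close the C5–C4 bond through the same all-equatorial chair and give 12.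

Step 5. The β-hydroxy aldehyde may lose benzyl alcohol by β-elimination or epimerize at its α-carbon before the olefination is complete. The fallback sets out from 7 and comes back at 10, and masks the carbinol first. Silylation of 7 (Et3SiCl, imidazole, CH2Cl2) should give methyl (2R,3R)-2-[(benzyloxy)methyl]-3-[(triethylsilyl)oxy]butanoate F3. Partial reduction (iBu2AlH, CH2Cl2, −78 °C) should give (2R,3R)-2-[(benzyloxy)methyl]-3-[(triethylsilyl)oxy]butanal F4. Wittig reaction with ylide 4 (CH2Cl2, rt) should give 2-[3,4-bis(benzyloxy)phenyl]ethyl (2E,4R,5R)-4-[(benzyloxy)methyl]-5-[(triethylsilyl)oxy]hex-2-enoate F5, and desilylation (HF·pyridine, THF, 0 °C) should release 10.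

Step 7. Over-reduction of the C5=C6 enol ether double bond may set in during the slower cleavage of the alkyl benzyl ether, or the freed primary alcohol may lactonize onto the side-chain ester on prolonged reaction. The fallback sets out from 12 and comes back at 13 without any new compound: Lewis-acid debenzylation with a cation scavenger (BCl3, pentamethylbenzene, CH2Cl2, −78 °C, methanol quench) should remove all three benzyl groups without hydrogen and at low temperature.

Further compounds
F1 | step 6 | 2-[3,4-bis(benzyloxy)phenyl]ethyl (2E,4R,5R)-4-[(benzyloxy)methyl]-5-{[(1E)-3-methoxy-3-oxoprop-1-en-1-yl]oxy}hex-2-enoate | COC(=O)/C=C/O[C@H](C)[C@@H](COCc1ccccc1)/C=C/C(=O)OCCc1ccc(OCc2ccccc2)c(OCc2ccccc2)c1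
F2 | step 6 | 2-[3,4-bis(benzyloxy)phenyl]ethyl (2E,4R,5R)-4-[(benzyloxy)methyl]-5-{[(1Z)-2-iodo-3-methoxy-3-oxoprop-1-en-1-yl]oxy}hex-2-enoate | COC(=O)C(/I)=C/O[C@H](C)[C@@H](COCc1ccccc1)/C=C/C(=O)OCCc1ccc(OCc2ccccc2)c(OCc2ccccc2)c1
F3 | step 5 | methyl (2R,3R)-2-[(benzyloxy)methyl]-3-[(triethylsilyl)oxy]butanoate | CC[Si](CC)(CC)O[C@H](C)[C@@H](COCc1ccccc1)C(=O)OC
F4 | step 5 | (2R,3R)-2-[(benzyloxy)methyl]-3-[(triethylsilyl)oxy]butanal | CC[Si](CC)(CC)O[C@H](C)[C@@H](COCc1ccccc1)C=O
F5 | step 5 | 2-[3,4-bis(benzyloxy)phenyl]ethyl (2E,4R,5R)-4-[(benzyloxy)methyl]-5-[(triethylsilyl)oxy]hex-2-enoate | CC[Si](CC)(CC)O[C@H](C)[C@@H](COCc1ccccc1)/C=C/C(=O)OCCc1ccc(OCc2ccccc2)c(OCc2ccccc2)c1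
F0 | step 7 | none | none
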